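**Retrosynthetic overview**

- Target ⇐ hydrogenolysis of its bis(O-benzyl) ether ⇐ trans-selective α-benzylation (sets C8′) of a β-[aryl(hydroxy)methyl]-γ-butyrolactone with 4-benzyloxy-3-methoxybenzyl bromide.
- Hydroxy lactone ⇐ opening by water, with inversion at the benzylic carbon (sets C7), of the donor–acceptor cyclopropane in a (1S,5R,6R)-6-aryl-3-oxabicyclo[3.1.0]hexan-2-one.
- Bicyclic lactone ⇐ enantioselective intramolecular cyclopropanation of (E)-O-benzylconiferyl diazoacetate (sets C8 and the configuration of the future C7).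
- Diazoacetate ⇐ (E)-O-benzylconiferyl alcohol ⇐ cross-metathesis of benzyl isoeugenol with cis-2-butene-1,4-diol.
- Ring order: cyclopropane and γ-lactone close together in step 3; the cyclopropane is cleaved in step 4 and the lactone is carried to the target; both arenes are bought.

Assumption: the 4R dirhodium carboxamidate is taken to give the (1S,5R,6R) lactone, by analogy with the sense of induction known for simpler allylic diazoacetates (otherwise the 4S catalyst is used), and glyoxylic acid chloride p-toluenesulfonylhydrazone is taken as bought.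

**Route**

Step 1
Reactants: 1 benzyl isoeugenol [1-(benzyloxy)-2-methoxy-4-[(E)-prop-1-enyl]benzene]; 2 (Z)-but-2-ene-1,4-diol
Product: 3 (E)-3-[4-(benzyloxy)-3-methoxyphenyl]prop-2-en-1-ol (O-benzylconiferyl alcohol)
Conditions: second-generation Hoveyda–Grubbs catalyst RuCl2(H2IMes)(=CH-C6H4-2-OiPr) (3 mol %), 2 (4 equiv), CH2Cl2, 40 °C
Reagents that add atoms: none
Why: Olefin cross-metathesis exchanges the methyl-bearing alkylidene of 1 for the hydroxymethyl alkylidene of excess 2, and the conjugated disubstituted alkene forms under thermodynamic control as the E isomer; no stereocenter is formed.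

Step 2
Reactants: 3 (E)-3-[4-(benzyloxy)-3-methoxyphenyl]prop-2-en-1-ol; 4 glyoxylic acid chloride p-toluenesulfonylhydrazone
Product: 6 (2E)-3-[4-(benzyloxy)-3-methoxyphenyl]prop-2-en-1-yl diazoacetate, via tosylhydrazone ester 5 (not isolated)
Conditions: 4 (1.3 equiv), PhNMe2, CH2Cl2, 0 °C; then Et3N, 0 °C to rt
Reagents that add atoms: none
Why: House–Corey–Myers diazoacetate synthesis: O-acylation by the acid chloride, then base-induced loss of p-toluenesulfinate from the tosylhydrazone (Bamford–Stevens type), gives the diazo ester under non-acidic conditions that spare the ionisable electron-rich cinnamyl ester; no stereocenter is formed.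

Step 3
Reactants: 6 (2E)-3-[4-(benzyloxy)-3-methoxyphenyl]prop-2-en-1-yl diazoacetate
Product: 7 (1S,5R,6R)-6-[4-(benzyloxy)-3-methoxyphenyl]-3-oxabicyclo[3.1.0]hexan-2-one
Conditions: Rh2(4R-MPPIM)4 [dirhodium tetrakis(methyl (4R)-2-oxo-1-(3-phenylpropanoyl)imidazolidine-4-carboxylate)] (1 mol %), CH2Cl2, reflux, 6 added over 10 h
Reagents that add atoms: none
Why: Enantioselective intramolecular cyclopropanation of an allylic diazoacetate (Doyle cyclopropanation): the chiral carboxamidate ligands select the alkene face (about 95% ee expected for an E-cinnamyl ester), which sets C1 and C5, while the E geometry is transferred stereospecifically so the aryl group at C6 is exo, and cyclopropane and γ-lactone close in the same carbene-transfer event.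

Step 4
Reactants: 7 (1S,5R,6R)-6-[4-(benzyloxy)-3-methoxyphenyl]-3-oxabicyclo[3.1.0]hexan-2-one
Product: 8 (4R)-4-{(R)-[4-(benzyloxy)-3-methoxyphenyl](hydroxy)methyl}oxolan-2-one
Conditions: Sc(OTf)3 (10 mol %), H2O (10 equiv), THF, 0 °C to rt; NaHCO3 quench at full conversion
Reagents that add atoms: water, O
Why: Proposed new method: Sc3+ on the lactone carbonyl weakens the exo C1–C6 bond (the one aligned with the carbonyl π* and pushed by the p-alkoxyaryl donor) and water attacks C6 from the side opposite the departing enolate carbon, so C6 is inverted to the (R)-carbinol while C5 is untouched and no second arene is yet present to trap a benzylic cation; the closest known reaction is the stereoinvertive Lewis acid-catalysed SN2-type opening of aryl cyclopropane-1,1-diesters by O-nucleophiles, the single lactone acceptor being the untested element.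

Step 5
Reactants: 9 4-(benzyloxy)-3-methoxybenzyl alcohol
Product: 10 4-(benzyloxy)-3-methoxybenzyl bromide
Conditions: PBr3 (0.4 equiv), Et2O, 0 °C; used fresh
Reagents that add atoms: phosphorus tribromide, BrP(Br)Br
Why: Alcohol-to-bromide conversion through the phosphite ester and bromide displacement at an activated benzylic carbon; no stereocenter is involved.

Step 6
Reactants: 8 (4R)-4-{(R)-[4-(benzyloxy)-3-methoxyphenyl](hydroxy)methyl}oxolan-2-one; 10 4-(benzyloxy)-3-methoxybenzyl bromide
Product: 12 (3R,4R)-3-[4-(benzyloxy)-3-methoxybenzyl]-4-{(R)-[4-(benzyloxy)-3-methoxyphenyl](hydroxy)methyl}oxolan-2-one, via dilithium alkoxide enolate 11 (not isolated)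
Conditions: 8 added to LiN(iPr)2 (2.2 equiv), THF, −78 °C; 10 (1.2 equiv), −78 to −45 °C; AcOH, −78 °C
Reagents that add atoms: none
Why: Dianion alkylation of a hydroxy lactone: the lithium enolate is C-benzylated anti to the bulky C4 substituent, which sets C3 as R (trans), while the lithium alkoxide is inert to the bromide at low temperature and the lactone cannot translactonise while it is held as its enolate.

Step 7
Reactants: 12 (3R,4R)-3-[4-(benzyloxy)-3-methoxybenzyl]-4-{(R)-[4-(benzyloxy)-3-methoxyphenyl](hydroxy)methyl}oxolan-2-one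
Product: 13 (3R,4R)-4-[(R)-hydroxy(4-hydroxy-3-methoxyphenyl)methyl]-3-(4-hydroxy-3-methoxybenzyl)oxolan-2-one [(7R,8R,8′R)-7-hydroxymatairesinol, allo-hydroxymatairesinol]
Conditions: H2 (1 atm), 10% Pd/C, EtOAc, rt, stopped at full conversion
Reagents that add atoms: none
Why: Catalytic hydrogenolysis of the two aryl benzyl ethers, which under neutral conditions at 1 atm cleave much faster than the secondary benzylic C–OH bond, so the carbinol and the three stereocenters are untouched.

**Compound list**

1 | benzyl isoeugenol, 1-(benzyloxy)-2-methoxy-4-[(E)-prop-1-enyl]benzene | C/C=C/c1ccc(OCc2ccccc2)c(OC)c1 | starting material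
2 | (Z)-but-2-ene-1,4-diol | OC/C=C\CO | starting material
3 | (E)-3-[4-(benzyloxy)-3-methoxyphenyl]prop-2-en-1-ol | OC/C=C/c1ccc(OCc2ccccc2)c(OC)c1 | intermediate
4 | glyoxylic acid chloride p-toluenesulfonylhydrazone | Cc1ccc(cc1)S(=O)(=O)NN=CC(Cl)=O | starting material
5 | tosylhydrazone ester, (2E)-3-[4-(benzyloxy)-3-methoxyphenyl]prop-2-en-1-yl 2-[2-(4-methylbenzenesulfonyl)hydrazinylidene]acetate (formed in the flask) | Cc1ccc(cc1)S(=O)(=O)NN=CC(=O)OC/C=C/c1ccc(OCc2ccccc2)c(OC)c1 | intermediate
6 | (2E)-3-[4-(benzyloxy)-3-methoxyphenyl]prop-2-en-1-yl diazoacetate | [N-]=[N+]=CC(=O)OC/C=C/c1ccc(OCc2ccccc2)c(OC)c1 | intermediate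
7 | (1S,5R,6R)-6-[4-(benzyloxy)-3-methoxyphenyl]-3-oxabicyclo[3.1.0]hexan-2-one (aryl exo) | O=C1OC[C@@H]2[C@@H](c3ccc(OCc4ccccc4)c(OC)c3)[C@H]12 | intermediate
8 | (4R)-4-{(R)-[4-(benzyloxy)-3-methoxyphenyl](hydroxy)methyl}oxolan-2-one | C1C(=O)OC[C@@H]1[C@@H](O)c2ccc(OCc3ccccc3)c(OC)c2 | intermediate
9 | 4-(benzyloxy)-3-methoxybenzyl alcohol | OCc1ccc(OCc2ccccc2)c(OC)c1 | starting material
10 | 4-(benzyloxy)-3-methoxybenzyl bromide | BrCc1ccc(OCc2ccccc2)c(OC)c1 | intermediate
11 | dilithium alkoxide enolate of 8 (formed in the flask) | C1=C([O-])OC[C@@H]1[C@@H]([O-])c2ccc(OCc3ccccc3)c(OC)c2.[Li+].[Li+] | intermediate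
12 | (3R,4R)-3-[4-(benzyloxy)-3-methoxybenzyl]-4-{(R)-[4-(benzyloxy)-3-methoxyphenyl](hydroxy)methyl}oxolan-2-one | COc1cc(C[C@H]2C(=O)OC[C@@H]2[C@@H](O)c2ccc(OCc3ccccc3)c(OC)c2)ccc1OCc1ccccc1 | intermediate
13 | (3R,4R)-4-[(R)-hydroxy(4-hydroxy-3-methoxyphenyl)methyl]-3-(4-hydroxy-3-methoxybenzyl)oxolan-2-one, allo-hydroxymatairesinol | COc1cc(C[C@H]2C(=O)OC[C@@H]2[C@@H](O)c2ccc(O)c(OC)c2)ccc1O | target

**Step count and risks**

Total steps: 7. Longest linear sequence: 6 (steps 1, 2, 3, 4, 6, 7).

Step 4 (most likely to fail). The single-acceptor cyclopropane may need conditions strong enough to ionise the benzylic carbon, giving a mixture at C7, or the product carbinol may epimerise or translactonise under the acid. The fallback sets out from 7 and returns at 8, and takes the stereochemical demand off the ring opening. Compound 7 is opened under deliberately ionising conditions (TfOH 5 mol %, (CF3)2CHOH/H2O, rt) to the carbinol-epimer mixture of the hydroxy lactone F1. The mixture is oxidised with MnO2 in CH2Cl2 to the single aryl ketone (4R)-4-[4-(benzyloxy)-3-methoxybenzoyl]oxolan-2-one F2. F2 is reduced under reagent control with (S)-2-methyl-CBS-oxazaborolidine and BH3·SMe2 in THF at −20 °C to give 8; the aryl-as-large-group model predicts the R carbinol, and the antipodal catalyst is used if the branched alkyl side dominates.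

Step 6. The unprotected dianion may translactonise through the γ-alkoxide before enolisation, O-alkylate, or convert poorly. The fallback sets out from 8 and returns at 12, and masks the carbinol so that a simple mono-enolate is alkylated. Compound 8 is silylated (Et3SiCl, imidazole, CH2Cl2) to the triethylsilyl ether (4R)-4-{(R)-[4-(benzyloxy)-3-methoxyphenyl](triethylsilyloxy)methyl}oxolan-2-one F3. Its lithium enolate (LiN(SiMe3)2, THF, −78 °C) is alkylated with 10 to the trans-disubstituted silyl ether F4. Buffered fluoride (Bu4NF/AcOH, THF, 0 °C) then removes the silyl group to give 12.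

Step 7. Hydrogenolysis may also remove the electron-rich benzylic hydroxyl and give the matairesinol skeleton. The fallback sets out from 12 and returns at 13, and shields the carbinol during the reduction. Compound 12 is converted (tBuMe2SiCl, imidazole, DMF) to the tert-butyldimethylsilyl ether F5. The two aryl benzyl ethers of F5 are hydrogenolysed (H2, Pd/C, EtOAc) to the diphenol silyl ether F6. F6 is desilylated with HF·pyridine in THF at 0 °C to give 13.

**Further compounds**

F1 | step 4 | (4R)-4-{[4-(benzyloxy)-3-methoxyphenyl](hydroxy)methyl}oxolan-2-one, mixture of epimers at the carbinol carbon | C1C(=O)OC[C@@H]1C(O)c2ccc(OCc3ccccc3)c(OC)c2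
F2 | step 4 | (4R)-4-[4-(benzyloxy)-3-methoxybenzoyl]oxolan-2-one | C1C(=O)OC[C@@H]1C(=O)c2ccc(OCc3ccccc3)c(OC)c2
F3 | step 6 | (4R)-4-{(R)-[4-(benzyloxy)-3-methoxyphenyl](triethylsilyloxy)methyl}oxolan-2-one | C1C(=O)OC[C@@H]1[C@@H](O[Si](CC)(CC)CC)c2ccc(OCc3ccccc3)c(OC)c2
F4 | step 6 | (3R,4R)-3-[4-(benzyloxy)-3-methoxybenzyl]-4-{(R)-[4-(benzyloxy)-3-methoxyphenyl](triethylsilyloxy)methyl}oxolan-2-one | COc1cc(C[C@H]2C(=O)OC[C@@H]2[C@@H](O[Si](CC)(CC)CC)c2ccc(OCc3ccccc3)c(OC)c2)ccc1OCc1ccccc1
F5 | step 7 | (3R,4R)-3-[4-(benzyloxy)-3-methoxybenzyl]-4-{(R)-[4-(benzyloxy)-3-methoxyphenyl](tert-butyldimethylsilyloxy)methyl}oxolan-2-one | COc1cc(C[C@H]2C(=O)OC[C@@H]2[C@@H](O[Si](C)(C)C(C)(C)C)c2ccc(OCc3ccccc3)c(OC)c2)ccc1OCc1ccccc1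
F6 | step 7 | (3R,4R)-4-{(R)-(tert-butyldimethylsilyloxy)(4-hydroxy-3-methoxyphenyl)methyl}-3-(4-hydroxy-3-methoxybenzyl)oxolan-2-one | COc1cc(C[C@H]2C(=O)OC[C@@H]2[C@@H](O[Si](C)(C)C(C)(C)C)c2ccc(O)c(OC)c2)ccc1O
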